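**Plan**
Numbering: ring A is the cyclohexane (C1 carbinol carbon with methyl C7, C2 bearing ring B, C4 bearing the isopropenyl group); ring B is the acylphloroglucinol-derived ring C1'–C6' (C1' on C2, C3' the diprenyl carbon, C5' the acyl carbon).
Retrosynthesis cuts, in this order, the two C3'–prenyl bonds (dearomatising alkylation of a phenol), the three phenol protecting groups, C1–C7 (methyl onto a C1 ketone) and C2–C1' (arylation of a regiodefined enol derivative).
Forward, no ring is formed: the cyclobutane of (+)-nopinone is opened to a C4-chiral cyclohexenyl acetate, its silyl enol ether is joined to a brominated tris-MOM phlorisobutyrophenone, then methylation, MOM removal and double prenylation follow.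
Enabling feature: in ring A, C1 carries methyl C7 and a hydroxyl that is cis to the aryl group on C2 (ring B through C1') and to the isopropenyl group on C4, the pattern left by equatorial methyl attack on the C1 ketone of a cis-2-aryl-4-isopropenylcyclohexanone.
Stereochemistry: C4 is the surviving pinane stereocentre, C2 is set by equilibration to the diequatorial cis ketone, and C1 by substrate-controlled methyl addition.

Key step: step 6

Remark: (+)-nopinone, the ozonolysis product of (−)-β-pinene, is taken as the commercial entry to ring A, and the target is drawn as the dienol-ketone tautomer given.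

Step 1
Reactants: 1 (1R,5S)-6,6-dimethylbicyclo[3.1.1]heptan-2-one [(+)-nopinone]
Product: 2 (S)-4-(prop-1-en-2-yl)cyclohex-1-en-1-yl acetate
Conditions: Ac2O, BF3·OEt2 (0.3 equiv), Zn(OAc)2 (0.3 equiv), CH2Cl2, 0 °C to rt
Reagents that add atoms: acetic anhydride, CC(=O)OC(C)=O
Why: Lewis acid-promoted acylative fragmentation of the cyclobutyl ketone breaks the bond between the α-bridgehead and the gem-dimethyl carbon, the tertiary cation loses a methyl proton to give the isopropenyl group and the enol oxygen is acetylated, so that the enol double bond points only toward the former bridgehead and the untouched second bridgehead becomes C4 (S) of ring A.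

Step 2
Reactants: 2 (S)-4-(prop-1-en-2-yl)cyclohex-1-en-1-yl acetate
Product: 4 (S)-trimethyl{[4-(prop-1-en-2-yl)cyclohex-1-en-1-yl]oxy}silane, via lithium enolate 3 (not isolated)
Conditions: MeLi (2.1 equiv), THF, −78 to 0 °C; then TMSCl (2.5 equiv), −78 °C to rt; pentane, filtration
Reagents that add atoms: chlorotrimethylsilane, C[Si](C)(C)Cl
Why: Cleavage of the enol ester by double addition of methyllithium to the acetyl group releases the lithium enolate in the absence of any ketone that could shuttle protons, and O-silylation of this enolate fixes the position of the double bond, the only element that distinguishes C2 from C6 and so keeps C4 stereogenic.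

Step 3
Reactants: 5 phlorisobutyrophenone [2-methyl-1-(2,4,6-trihydroxyphenyl)propan-1-one]
Product: 6 2-methyl-1-[2,4,6-tris(methoxymethoxy)phenyl]propan-1-one
Conditions: NaH (3.5 equiv), MOMCl (3.6 equiv), DMF, 0 °C to rt
Reagents that add atoms: chloromethyl methyl ether, COCCl
Why: Williamson-type O-alkylation of the three sodium phenoxides by the hard α-chloro ether should give the tris-acetal, the strong base being needed for the two hydroxyls that are hydrogen-bonded to the ketone.

Step 4
Reactants: 6 2-methyl-1-[2,4,6-tris(methoxymethoxy)phenyl]propan-1-one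
Product: 7 1-[3-bromo-2,4,6-tris(methoxymethoxy)phenyl]-2-methylpropan-1-one
Conditions: NBS (1.0 equiv), MeCN, 0 °C
Reagents that add atoms: N-bromosuccinimide, O=C1CCC(=O)N1Br
Why: Electrophilic aromatic bromination of the trialkoxyarene should occur at one of its two equivalent ring CH positions, which are far more nucleophilic than the enol of the hindered ketone, and one equivalent of the neutral bromine source should stop at the monobromide without liberating acid that would cleave the acetals.

Step 5
Reactants: 4 (S)-trimethyl{[4-(prop-1-en-2-yl)cyclohex-1-en-1-yl]oxy}silane (1.3 equiv); 7 1-[3-bromo-2,4,6-tris(methoxymethoxy)phenyl]-2-methylpropan-1-one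
Product: 9 (2R,4S)-2-[3-(2-methylpropanoyl)-2,4,6-tris(methoxymethoxy)phenyl]-4-(prop-1-en-2-yl)cyclohexan-1-one (cis ketone), via trans C2 epimer 8 (not isolated)
Conditions: Pd(OAc)2 (5 mol %), P(t-Bu)3 (10 mol %), ZnF2 (0.7 equiv), CsF (0.4 equiv), DMF, 80 °C; then DBU (0.2 equiv), CH2Cl2, rt
Reagents that add atoms: none
Why: Palladium-catalysed α-arylation of a silyl enol ether under fluoride activation (enolate arylation of the Buchwald–Hartwig type) should form C2–C1' at the enol carbon defined in step 1 without a strong base that would enolise the aryl ketone, and the epimerisable C2 centre is driven by DBU from any trans epimer 8 to the cis ketone 9 in which the aryl and isopropenyl groups are both equatorial.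

Step 6
Reactants: 9 (2R,4S)-2-[3-(2-methylpropanoyl)-2,4,6-tris(methoxymethoxy)phenyl]-4-(prop-1-en-2-yl)cyclohexan-1-one
Product: 10 1-{3-[(1R,2R,5S)-2-hydroxy-2-methyl-5-(prop-1-en-2-yl)cyclohexyl]-2,4,6-tris(methoxymethoxy)phenyl}-2-methylpropan-1-one [ring A: 1R,2R,4S; hydroxyl cis to aryl and to isopropenyl]
Conditions: CeCl3 (anhydrous, 1.6 equiv), MeLi (1.5 equiv), THF, −78 °C, 1 h; then 9, −78 °C; sat. aq NH4Cl
Reagents that add atoms: methyllithium, C[Li] (delivered as methylcerium dichloride made in the flask, C[Ce](Cl)Cl)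
Why: Methylcerium dichloride, formed from MeLi and CeCl3, is strongly oxophilic but weakly basic, so the methyl group should add to the cerium-activated C1 carbonyl (forming C1–C7) instead of removing the acidic benzylic C2–H. The closest known reaction type is the equatorial addition of organocerium and Grignard reagents to 2-substituted cyclohexanones such as menthone. No ring is closed in this step. The one new stereocentre, C1, is controlled by the chair of 9 in which the C2 aryl and C4 isopropenyl groups are both equatorial: the axial trajectory is obstructed by the axial hydrogens on C3 and C5 and would bring the methyl group in cis to the bulky aryl group, so methyl should enter equatorially, trans to the aryl group, and leave the hydroxyl axial and cis to both ring substituents (1R). The step needs facial selectivity at C1, chemoselectivity between two ketones and addition in preference to enolisation; the equatorial di-ortho-substituted aryl group on C2 secures the first, the twist and double ortho-flanking of the aryl isopropyl ketone (unreactive to carbonyl addition in the manner of mesityl ketones) the second, and the low basicity of the cerium reagent at −78 °C the third.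

Step 7
Reactants: 10 1-{3-[(1R,2R,5S)-2-hydroxy-2-methyl-5-(prop-1-en-2-yl)cyclohexyl]-2,4,6-tris(methoxymethoxy)phenyl}-2-methylpropan-1-one
Product: 12 1-{2,4,6-trihydroxy-3-[(1R,2R,5S)-2-hydroxy-2-methyl-5-(prop-1-en-2-yl)cyclohexyl]phenyl}-2-methylpropan-1-one, via tetrakis(trimethylsilyl) ether 11 (not isolated)
Conditions: TMSOTf (8 equiv), 2,2'-bipyridyl (12 equiv), CH2Cl2, 0 °C to rt; then H2O, rt
Reagents that add atoms: none
Why: Lewis acid-mediated acetal cleavage with the TMSOTf–2,2'-bipyridyl pair should convert each aryl MOM ether into an aryl trimethylsilyl ether (the tertiary alcohol is silylated too) and the water added afterwards hydrolyses the four O–Si bonds under the mild buffering of bipyridinium triflate, so that no strong protic acid is present that could ionise the tertiary carbinol or protonate the isopropenyl group.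

Step 8
Reactants: 12 1-{2,4,6-trihydroxy-3-[(1R,2R,5S)-2-hydroxy-2-methyl-5-(prop-1-en-2-yl)cyclohexyl]phenyl}-2-methylpropan-1-one; 13 prenyl bromide (1-bromo-3-methylbut-2-ene)
Product: 15 3,5-dihydroxy-4-[(1R,2R,5S)-2-hydroxy-2-methyl-5-(prop-1-en-2-yl)cyclohexyl]-2-(2-methylpropanoyl)-6,6-bis(3-methylbut-2-en-1-yl)cyclohexa-2,4-dien-1-one (target), via 3'-prenyl triol 14 (not isolated)
Conditions: NaOMe (3 equiv), MeOH, 0 °C; 13 (2.3 equiv), 0 °C to rt; aq NaH2PO4
Reagents that add atoms: prenyl bromide 13, CC(C)=CCBr
Why: Base-mediated dearomatising C-alkylation of the acylphloroglucinol anion (the type used for gem-dialkylated acylphloroglucinols) should prenylate the only unsubstituted ring carbon C3' to give 14 and then alkylate the same carbon of its anion a second time, because C1' is shielded by ring A and C5' is deactivated by the acyl group, which leaves the enolised triketone of the target with the three ring A stereocentres untouched.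

**Compound list**
1 | (1R,5S)-6,6-dimethylbicyclo[3.1.1]heptan-2-one, (+)-nopinone | CC1(C)[C@H]2CCC(=O)[C@@H]1C2 | starting material
2 | (S)-4-(prop-1-en-2-yl)cyclohex-1-en-1-yl acetate | C=C(C)[C@H]1CCC(OC(C)=O)=CC1 | intermediate
3 | lithium (S)-4-(prop-1-en-2-yl)cyclohex-1-en-1-olate | C=C(C)[C@H]1CCC(O[Li])=CC1 | intermediate
4 | (S)-trimethyl{[4-(prop-1-en-2-yl)cyclohex-1-en-1-yl]oxy}silane | C=C(C)[C@H]1CCC(O[Si](C)(C)C)=CC1 | intermediate
5 | phlorisobutyrophenone, 2-methyl-1-(2,4,6-trihydroxyphenyl)propan-1-one | CC(C)C(=O)c1c(O)cc(O)cc1O | starting material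
6 | 2-methyl-1-[2,4,6-tris(methoxymethoxy)phenyl]propan-1-one | CC(C)C(=O)c1c(OCOC)cc(OCOC)cc1OCOC | intermediate
7 | 1-[3-bromo-2,4,6-tris(methoxymethoxy)phenyl]-2-methylpropan-1-one | CC(C)C(=O)c1c(OCOC)cc(OCOC)c(Br)c1OCOC | intermediate
8 | (2S,4S)-2-[3-(2-methylpropanoyl)-2,4,6-tris(methoxymethoxy)phenyl]-4-(prop-1-en-2-yl)cyclohexan-1-one (trans epimer) | C=C(C)[C@H]1CCC(=O)[C@H](c2c(OCOC)cc(OCOC)c(C(=O)C(C)C)c2OCOC)C1 | intermediate
9 | (2R,4S)-2-[3-(2-methylpropanoyl)-2,4,6-tris(methoxymethoxy)phenyl]-4-(prop-1-en-2-yl)cyclohexan-1-one (cis ketone) | C=C(C)[C@H]1CCC(=O)[C@@H](c2c(OCOC)cc(OCOC)c(C(=O)C(C)C)c2OCOC)C1 | intermediate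
10 | 1-{3-[(1R,2R,5S)-2-hydroxy-2-methyl-5-(prop-1-en-2-yl)cyclohexyl]-2,4,6-tris(methoxymethoxy)phenyl}-2-methylpropan-1-one | C=C(C)[C@H]1CC[C@@](C)(O)[C@@H](c2c(OCOC)cc(OCOC)c(C(=O)C(C)C)c2OCOC)C1 | intermediate
11 | tetrakis(trimethylsilyl) ether of 12 (three aryl O–Si and the tertiary O–Si; ring A 1R,2R,4S) | C=C(C)[C@H]1CC[C@@](C)(O[Si](C)(C)C)[C@@H](c2c(O[Si](C)(C)C)cc(O[Si](C)(C)C)c(C(=O)C(C)C)c2O[Si](C)(C)C)C1 | intermediate
12 | 1-{2,4,6-trihydroxy-3-[(1R,2R,5S)-2-hydroxy-2-methyl-5-(prop-1-en-2-yl)cyclohexyl]phenyl}-2-methylpropan-1-one | C=C(C)[C@H]1CC[C@@](C)(O)[C@@H](c2c(O)cc(O)c(C(=O)C(C)C)c2O)C1 | intermediate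
13 | prenyl bromide, 1-bromo-3-methylbut-2-ene | CC(C)=CCBr | starting material
14 | 1-{2,4,6-trihydroxy-3-[(1R,2R,5S)-2-hydroxy-2-methyl-5-(prop-1-en-2-yl)cyclohexyl]-5-(3-methylbut-2-en-1-yl)phenyl}-2-methylpropan-1-one | C=C(C)[C@H]1CC[C@@](C)(O)[C@@H](c2c(O)c(CC=C(C)C)c(O)c(C(=O)C(C)C)c2O)C1 | intermediate
15 | 3,5-dihydroxy-4-[(1R,2R,5S)-2-hydroxy-2-methyl-5-(prop-1-en-2-yl)cyclohexyl]-2-(2-methylpropanoyl)-6,6-bis(3-methylbut-2-en-1-yl)cyclohexa-2,4-dien-1-one | C=C(C)[C@H]1CC[C@@](C)(O)[C@@H](C2=C(O)C(CC=C(C)C)(CC=C(C)C)C(=O)C(C(=O)C(C)C)=C2O)C1 | target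

**Step count**
Total: 8 steps. Longest linear sequence: 6 steps (1, 2, 5, 6, 7, 8 from nopinone; the aryl branch 3, 4, 5, 6, 7, 8 is equally long).

**Steps most likely to fail**

Step 5 (arylation). The coupling may stall at the crowded arylpalladium centre flanked by two MOM ethers. Protodesilylation of 4 may also outrun it, which would give achiral 4-isopropenylcyclohexanone and erase the regiochemical information that carries the C4 configuration. The fallback marks C2 before the coupling and joins two sp2 carbons instead. Setting out from 4, Saegusa–Ito oxidation (Pd(OAc)2 cat., O2, DMSO) would give (S)-4-(prop-1-en-2-yl)cyclohex-2-en-1-one F1, and α-iodination (I2, pyridine, CH2Cl2) would give (S)-2-iodo-4-(prop-1-en-2-yl)cyclohex-2-en-1-one F2. Bromide 7 would be converted by Miyaura borylation (B2pin2, KOAc, Pd(OAc)2, SPhos, dioxane, 80 °C) into the pinacol boronate 2-methyl-1-[2,4,6-tris(methoxymethoxy)-3-(4,4,5,5-tetramethyl-1,3,2-dioxaborolan-2-yl)phenyl]propan-1-one F3. Suzuki–Miyaura coupling of F2 and F3 (Pd(OAc)2, SPhos, K3PO4, toluene/H2O, 60 °C) would give the 2-aryl enone (S)-2-[3-(2-methylpropanoyl)-2,4,6-tris(methoxymethoxy)phenyl]-4-(prop-1-en-2-yl)cyclohex-2-en-1-one F4. Conjugate reduction of its enone double bond with Li[HB(s-Bu)3] (THF, −78 °C), aqueous NH4Cl quench and the DBU equilibration of step 5 would come back to the route at 9.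

Step 6 (key step). Methyl transfer may stall because the reagent deprotonates the acidic benzylic C2–H. Forcing the reaction with more reagent or higher temperature may then bring in attack on, or enolisation of, the aryl isopropyl ketone and erode the facial selectivity. The fallback leaves the acyl group out until the carbinol is in place, so that the methylation can be driven with a large excess of reagent. Commercial phloroglucinol would be protected (NaH, MOMCl, DMF) to 1,3,5-tris(methoxymethoxy)benzene F5 and brominated (NBS, MeCN) to 2-bromo-1,3,5-tris(methoxymethoxy)benzene F6. Setting out from 4, coupling with F6 under the conditions of step 5 would give (2R,4S)-4-(prop-1-en-2-yl)-2-[2,4,6-tris(methoxymethoxy)phenyl]cyclohexan-1-one F7. Methylation (MeLi, CeCl3 in excess, or MeMgBr, THF) would give (1R,2R,4S)-1-methyl-4-(prop-1-en-2-yl)-2-[2,4,6-tris(methoxymethoxy)phenyl]cyclohexan-1-ol F8. n-BuLi (2.2 equiv, THF, 0 °C) would remove the hydroxyl proton and then the ring proton between two MOM ethers (both such positions are equivalent) to give the O,C-dilithio derivative of F8 F9. Acylation with N-methoxy-N-methylisobutyramide and aqueous NH4Cl quench would come back to the route at 10.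

Step 8 (double prenylation). The phloroglucinol anion may be alkylated on oxygen, may stop after one prenyl group because the acidic product consumes base, or may be attacked at C1'. The fallback replaces the alkyl halide by a π-allyl electrophile. Setting out from 12, Tsuji–Trost allylation with 3-methylbut-2-en-1-yl methyl carbonate and Pd(PPh3)4 in THF (rt to 50 °C) would generate methoxide as the only base. O-Prenyl ethers re-ionise under the zerovalent palladium catalyst and should funnel to the C-prenylated products, passing through 14 and coming back to the route at 15. This fallback adds no new compound (F0).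

**Further compounds**
F1 | step 5 | (S)-4-(prop-1-en-2-yl)cyclohex-2-en-1-one | C=C(C)[C@H]1CCC(=O)C=C1
F2 | step 5 | (S)-2-iodo-4-(prop-1-en-2-yl)cyclohex-2-en-1-one | C=C(C)[C@H]1CCC(=O)C(I)=C1
F3 | step 5 | 2-methyl-1-[2,4,6-tris(methoxymethoxy)-3-(4,4,5,5-tetramethyl-1,3,2-dioxaborolan-2-yl)phenyl]propan-1-one | CC(C)C(=O)c1c(OCOC)cc(OCOC)c(B2OC(C)(C)C(C)(C)O2)c1OCOC
F4 | step 5 | (S)-2-[3-(2-methylpropanoyl)-2,4,6-tris(methoxymethoxy)phenyl]-4-(prop-1-en-2-yl)cyclohex-2-en-1-one | C=C(C)[C@H]1CCC(=O)C(c2c(OCOC)cc(OCOC)c(C(=O)C(C)C)c2OCOC)=C1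
F5 | step 6 | 1,3,5-tris(methoxymethoxy)benzene | COCOc1cc(OCOC)cc(OCOC)c1
F6 | step 6 | 2-bromo-1,3,5-tris(methoxymethoxy)benzene | COCOc1cc(OCOC)c(Br)c(OCOC)c1
F7 | step 6 | (2R,4S)-4-(prop-1-en-2-yl)-2-[2,4,6-tris(methoxymethoxy)phenyl]cyclohexan-1-one | C=C(C)[C@H]1CCC(=O)[C@@H](c2c(OCOC)cc(OCOC)cc2OCOC)C1
F8 | step 6 | (1R,2R,4S)-1-methyl-4-(prop-1-en-2-yl)-2-[2,4,6-tris(methoxymethoxy)phenyl]cyclohexan-1-ol | C=C(C)[C@H]1CC[C@@](C)(O)[C@@H](c2c(OCOC)cc(OCOC)cc2OCOC)C1
F9 | step 6 | O,C-dilithio derivative of F8 (lithium alkoxide at C1 and aryllithium between two MOM ethers) | C=C(C)[C@H]1CC[C@@](C)(O[Li])[C@@H](c2c(OCOC)cc(OCOC)c([Li])c2OCOC)C1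
F0 | step 8 | none | none
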